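Take logs.

| flask | substrate | coupling partner | free catalyst | remark |
|---|---|---|---|---|
| ochre | 0.42 M | 1.1 equiv | 1.3 mol% | run made earlier |
| grey | 0.66 M | 1.1 equiv | 1.3 mol% | run made earlier |
| blue | 0.30 M | 2.2 equiv | 1.3 mol% | run made earlier |
| flask | 0.30 M | 1.10 equiv | 1.3 mol% |  |

| run | time / s | product / % | substrate / % |
|---|---|---|---|
| ochre | 15.0 | 14.9 | 85.0 |
| ochre | 30.0 | 28.6 | 72.0 |
| ochre | 40.0 | 36.3 | 63.9 |
| ochre | 60.0 | 47.4 | 51.1 |
| ochre | 80.0 | 57.6 | 43.9 |
| ochre | 90.0 | 61.5 | 38.7 |
| grey | 10.0 | 12.3 | 88.0 |
| grey | 12.0 | 14.5 | 85.2 |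
| grey | 20.0 | 24.0 | 75.6 |
| grey | 25.0 | 29.0 | 70.5 |
| grey | 40.0 | 42.8 | 58.4 |
| grey | 60.0 | 55.8 | 44.4 |
| grey | 90.0 | 66.8 | 32.7 |
| blue | 10.0 | 11.5 | 88.4 |
| blue | 25.0 | 27.7 | 72.1 |
| blue | 40.0 | 41.5 | 58.2 |
| blue | 60.0 | 57.5 | 42.0 |
| blue | 90.0 | 75.4 | 24.4 |

(each reading ± 0.5 percentage points)

- apparent order in coupling partner when 50 % of the substrate are converted (percent change of the rate of making product for one percent more coupling partner charged)
- apparent order in free catalyst when 50 % of the substrate are converted (percent change of the rate of making product for one percent more free catalyst charged)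



Turn the question round. For the coupling partner not to matter, blue, which is this flask with twice the coupling partner, would have to make product at the flask's rate at 50 % conversion. Blue's product readings around that point give 0.144 M min⁻¹. Ochre and grey have the flask's equivalents and mol%, so every charge moves together between them. Their rates, 0.134 M min⁻¹ and 0.257 M min⁻¹, give a log-log slope of 1.44 against substrate charge. Extend that slope down to 0.30 M and you project 0.0826 M min⁻¹ for the flask. Blue then stands a factor 1.74 above the flask. The span order, the log10 of a rate factor over the log10 of the charge factor behind it, is 0.801. The opposite case needs a span order of zero, and this reckoning for the flask gives 0.801.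

The forecast gives 0.6 (0.42 to 0.78) for the coupling partner and 0.55 (0.3 to 1) for the free catalyst, and it warns that “the runs never vary catalyst independently”. Your span order, which compares blue with the projected flask, runs higher.

The flask gives 1.5 and 1.4, both above the forecast's ranges, and makes product at 0.0750 M min⁻¹ at 1.29 min.

    coupling partner + free catalyst → catalyst intermediate A (k = 4.30 L mol⁻¹ s⁻¹)
    catalyst intermediate A → by-product + catalyst intermediate B (k = 34.0 s⁻¹)
    catalyst intermediate B → catalyst intermediate C (k = 2.00 s⁻¹)
    substrate + catalyst intermediate C → catalyst intermediate D (k = 34.0 L mol⁻¹ s⁻¹)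
    catalyst intermediate D → free catalyst + product (k = 17.0 s⁻¹)
    2 coupling partner → homo dimer (k = 0.0130 L mol⁻¹ s⁻¹)

The simulated factor on the flask's rate with twice the coupling partner, 1.88, gives a span order of 0.907 beside your 0.801, yet the apparent order at the flask's own charge is higher. Run the flask without the path from two coupling partner to homo dimer and the order in coupling partner drops from 1.5 to 1.1. In the same run the order in free catalyst drops from 1.4 to 1.0.

The numbers in the tables come from a simulation for substances that don't exist; scatter was added.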